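Ring A is disconnected at C2–C3 and C4–C5. Its C2 hydroxyl, C3 methyl and C4 methoxyl form a resorcinol monomethyl ether, the pattern left when a vinylketene carbonyl (C2) is joined to a methoxyalkyne (C3, C4). Heating cyclobutenone 14 with 1-methoxyprop-1-yne 17 should make both bonds, close ring A and give phenol 22 with the two oxygens differentiated and only C1 open. Precursor 14 is 3-methylcyclobut-2-en-1-one carrying at its carbon 2 the future bridge CH2 and ring B as a tribenzyl ether. Hydrogenolysis and one double butanoylation at the only free carbon of each ring (C1, C5′) finish the synthesis.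

Key step: step 9

Remark: the target has no stereocentre. Ring A is numbered C1 (butanoyl), C2 (OH), C3 (CH3), C4 (OCH3), C5 (CH2 bridge), C6 (CH3); ring B is numbered C1′ (bridge) to C5′ (butanoyl).

Step 1
Reactants: 1 2-methylbenzene-1,3,5-triol
Product: 3 2,4,6-trihydroxy-3-methylbenzaldehyde, via aryliminium chloride 2 (not isolated)
Conditions: POCl3, DMF, EtOAc, 0 °C to rt; then H2O, 50 °C
Reagents that add atoms: N,N-dimethylformamide, CN(C)C=O; water, O
Why: Vilsmeier–Haack formylation attacks one of the two equivalent free ring carbons of the electron-rich triol, and the iminium group formed deactivates the ring against a second formylation before it is hydrolysed.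

Step 2
Reactants: 3 2,4,6-trihydroxy-3-methylbenzaldehyde
Product: 4 2,4,6-tris(benzyloxy)-3-methylbenzaldehyde
Conditions: BnBr (3.6 equiv), K2CO3, DMF, 60 °C
Reagents that add atoms: benzyl bromide, BrCc1ccccc1
Why: Williamson etherification of a formyl-deactivated phloroglucinol should go on oxygen and not on the ring carbon, and excess benzyl bromide in warm DMF should also etherify the two hydrogen-bonded ortho hydroxyls.

Step 3
Reactants: 4 2,4,6-tris(benzyloxy)-3-methylbenzaldehyde
Product: 5 [2,4,6-tris(benzyloxy)-3-methylphenyl]methanol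
Conditions: NaBH4, THF/MeOH, 0 °C
Reagents that add atoms: none
Why: Borohydride reduction of an aryl aldehyde leaves the benzyl ethers untouched.

Step 4
Reactants: 5 [2,4,6-tris(benzyloxy)-3-methylphenyl]methanol
Product: 6 1,3,5-tris(benzyloxy)-2-(bromomethyl)-4-methylbenzene
Conditions: PBr3 (0.4 equiv), Et2O, −20 °C; cold aq NaHCO3 wash; used at once as a cold solution
Reagents that add atoms: phosphorus tribromide, BrP(Br)Br
Why: Conversion of a benzylic alcohol into its bromide with PBr3 is fast at low temperature, and because the 2,4,6-trialkoxybenzyl bromide ionises easily it should be kept cold, acid-free and in solution until it is used.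

Step 5
Reactants: 7 ethoxyethyne; 6 1,3,5-tris(benzyloxy)-2-(bromomethyl)-4-methylbenzene
Product: 9 1,3,5-tris(benzyloxy)-2-(3-ethoxyprop-2-yn-1-yl)-4-methylbenzene, via lithium ethoxyacetylide 8 (not isolated)
Conditions: 7 (1.5 equiv), n-BuLi (1.4 equiv), THF, −78 °C; then DMPU, 6 in THF, −78 to 0 °C; aq NaHCO3 work-up, basic alumina
Reagents that add atoms: none
Why: SN2 alkylation of a lithium alkoxyacetylide in a dipolar cosolvent should be clean here because the primary benzylic bromide is highly reactive and has no β-hydrogen, so elimination cannot compete.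

Step 6
Reactants: 9 1,3,5-tris(benzyloxy)-2-(3-ethoxyprop-2-yn-1-yl)-4-methylbenzene; 10 acetyl chloride
Product: 12 3-ethoxy-2-{[2,4,6-tris(benzyloxy)-3-methylphenyl]methyl}cyclobut-2-en-1-one, via ketene 11 (not isolated)
Conditions: 10 (4 equiv, slow addition), Et3N (4.4 equiv), Et2O, 0 °C to rt
Reagents that add atoms: none
Why: In this [2+2] cycloaddition of ketene (made by dehydrochlorination of 10) with an ynol ether, the nucleophilic arylmethyl-bearing alkyne carbon bonds to the ketene carbonyl carbon, which puts the arylmethyl group at carbon 2 and the ethoxy group at carbon 3 of the cyclobutenone.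

Step 7
Reactants: 12 3-ethoxy-2-{[2,4,6-tris(benzyloxy)-3-methylphenyl]methyl}cyclobut-2-en-1-one
Product: 14 3-methyl-2-{[2,4,6-tris(benzyloxy)-3-methylphenyl]methyl}cyclobut-2-en-1-one, via lithium cyclobutenolate 13 (not isolated)
Conditions: MeLi (1.3 equiv), THF, −78 °C; then 1 M aq HCl, 0 °C
Reagents that add atoms: methyllithium, [Li]C; water, O
Why: 1,2-Addition of MeLi to the vinylogous ester carbonyl followed by acid hydrolysis with allylic transposition (Stork–Danheiser type) moves the carbonyl to the former ethoxy carbon, leaving the methyl at carbon 3 and the arylmethyl group at carbon 2; the racemic carbinol centre of 13 is destroyed in the same operation.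

Step 8
Reactants: 15 2-chloro-1,1-dimethoxyethane
Product: 17 1-methoxyprop-1-yne, via sodium methoxyacetylide 16 (not isolated)
Conditions: NaNH2 (3.1 equiv), liq. NH3, −33 °C; then MeI, −50 to −33 °C; distillation
Reagents that add atoms: iodomethane, CI
Why: Twofold elimination (HCl and methanol) from the chloroacetal with NaNH2 gives the sodium alkoxyacetylide, which is methylated on carbon by iodomethane in liquid ammonia, the classical alkoxyalkyne preparation.

Step 9
Reactants: 14 3-methyl-2-{[2,4,6-tris(benzyloxy)-3-methylphenyl]methyl}cyclobut-2-en-1-one; 17 1-methoxyprop-1-yne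
Product: 22 3-methoxy-2,5-dimethyl-4-{[2,4,6-tris(benzyloxy)-3-methylphenyl]methyl}phenol, via vinylketene 18 (not isolated), via 4-vinylcyclobutenone 19 (not isolated), via dienylketene 20 (not isolated), via cyclohexadienone 21 (not isolated)
Conditions: 17 (3 equiv), toluene, sealed tube, 80 °C then 110 °C
Reagents that add atoms: none
Why: Thermal 4π electrocyclic opening of 14 gives vinylketene 18, which adds 17 in a [2+2] cycloaddition (new bonds C2–C3 and C4–C5 of ring A) to give the transient four-membered ring of 19, and a second 4π opening gives dienylketene 20. Ring A then closes by a thermal disrotatory 6π electrocyclisation joining C1 to the ketene carbon C2, and dienone 21 tautomerises to the phenol. The closest known reaction type is the Danheiser benzannulation of cyclobutenones with alkoxyalkynes. No stereocentre remains in the product, the quaternary centre of 19 being transient and racemic. The step needs the regiochemistry of the [2+2], which the polarisation of the ynol ether secures: its methyl-bearing β-carbon is the nucleophilic end and bonds to the electrophilic ketene carbon, so the methyl lands on C3 between the two oxygens and the methoxyl on C4; the dienylketene geometries interconvert through 19, so only the one able to cyclise is drained.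

Step 10
Reactants: 22 3-methoxy-2,5-dimethyl-4-{[2,4,6-tris(benzyloxy)-3-methylphenyl]methyl}phenol
Product: 23 2-[(4-hydroxy-2-methoxy-3,6-dimethylphenyl)methyl]-4-methylbenzene-1,3,5-triol
Conditions: H2 (1 atm), 10% Pd/C, EtOAc/MeOH, rt; product kept under argon and used directly
Reagents that add atoms: none
Why: Catalytic hydrogenolysis cleaves the three aryl benzyl ethers and leaves the C4 methyl ether, the diarylmethane bridge and the ring methyls intact.

Step 11
Reactants: 23 2-[(4-hydroxy-2-methoxy-3,6-dimethylphenyl)methyl]-4-methylbenzene-1,3,5-triol; 24 butanoic acid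
Product: 25 1-{3-[(3-butanoyl-2,4,6-trihydroxy-5-methylphenyl)methyl]-6-hydroxy-4-methoxy-2,5-dimethylphenyl}butan-1-one (target)
Conditions: 24 (6 equiv), BF3·OEt2, 70 °C; aq NaOAc work-up
Reagents that add atoms: none
Why: Friedel–Crafts (Fries-type) C-acylation with the carboxylic acid in BF3·OEt2 can only reach the single unsubstituted carbon of each ring (C1, ortho to the C2 hydroxyl and para to OCH3; C5′, between two hydroxyls), so both ketones should form in one operation, with any aryl ester formed on the way rearranging under the same conditions.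

Compound list
1 | 2-methylbenzene-1,3,5-triol | Cc1c(O)cc(O)cc1O | starting material
2 | N-[(2,4,6-trihydroxy-3-methylphenyl)methylidene]-N-methylmethanaminium chloride | C[N+](C)=Cc1c(O)cc(O)c(C)c1O.[Cl-] | intermediate
3 | 2,4,6-trihydroxy-3-methylbenzaldehyde | O=Cc1c(O)cc(O)c(C)c1O | intermediate
4 | 2,4,6-tris(benzyloxy)-3-methylbenzaldehyde | O=Cc1c(OCc2ccccc2)c(C)c(OCc2ccccc2)cc1OCc1ccccc1 | intermediate
5 | [2,4,6-tris(benzyloxy)-3-methylphenyl]methanol | OCc1c(OCc2ccccc2)c(C)c(OCc2ccccc2)cc1OCc1ccccc1 | intermediate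
6 | 1,3,5-tris(benzyloxy)-2-(bromomethyl)-4-methylbenzene | BrCc1c(OCc2ccccc2)c(C)c(OCc2ccccc2)cc1OCc1ccccc1 | intermediate
7 | ethoxyethyne | C#COCC | starting material
8 | lithium ethoxyacetylide | [Li]C#COCC | intermediate
9 | 1,3,5-tris(benzyloxy)-2-(3-ethoxyprop-2-yn-1-yl)-4-methylbenzene | CCOC#CCc1c(OCc2ccccc2)c(C)c(OCc2ccccc2)cc1OCc1ccccc1 | intermediate
10 | acetyl chloride | CC(=O)Cl | starting material
11 | ketene | C=C=O | intermediate
12 | 3-ethoxy-2-{[2,4,6-tris(benzyloxy)-3-methylphenyl]methyl}cyclobut-2-en-1-one | CCOC1=C(Cc2c(OCc3ccccc3)c(C)c(OCc3ccccc3)cc2OCc2ccccc2)C(=O)C1 | intermediate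
13 | lithium 3-ethoxy-1-methyl-2-{[2,4,6-tris(benzyloxy)-3-methylphenyl]methyl}cyclobut-2-en-1-olate (racemic) | CCOC1=C(Cc2c(OCc3ccccc3)c(C)c(OCc3ccccc3)cc2OCc2ccccc2)C(C)(O[Li])C1 | intermediate
14 | 3-methyl-2-{[2,4,6-tris(benzyloxy)-3-methylphenyl]methyl}cyclobut-2-en-1-one | CC1=C(Cc2c(OCc3ccccc3)c(C)c(OCc3ccccc3)cc2OCc2ccccc2)C(=O)C1 | intermediate
15 | 2-chloro-1,1-dimethoxyethane | COC(CCl)OC | starting material
16 | sodium methoxyacetylide | [Na]C#COC | intermediate
17 | 1-methoxyprop-1-yne | CC#COC | intermediate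
18 | 3-methyl-2-{[2,4,6-tris(benzyloxy)-3-methylphenyl]methyl}buta-1,3-dien-1-one | C=C(C)C(Cc1c(OCc2ccccc2)c(C)c(OCc2ccccc2)cc1OCc1ccccc1)=C=O | intermediate
19 | 3-methoxy-2-methyl-4-(prop-1-en-2-yl)-4-{[2,4,6-tris(benzyloxy)-3-methylphenyl]methyl}cyclobut-2-en-1-one (racemic) | COC1=C(C)C(=O)C1(Cc1c(OCc2ccccc2)c(C)c(OCc2ccccc2)cc1OCc1ccccc1)C(C)=C | intermediate
20 | (3E)-3-methoxy-2,5-dimethyl-4-{[2,4,6-tris(benzyloxy)-3-methylphenyl]methyl}hexa-1,3,5-trien-1-one | O=C=C(C)/C(OC)=C(Cc1c(OCc2ccccc2)c(C)c(OCc2ccccc2)cc1OCc1ccccc1)\C(C)=C | intermediate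
21 | 3-methoxy-2,5-dimethyl-4-{[2,4,6-tris(benzyloxy)-3-methylphenyl]methyl}cyclohexa-2,4-dien-1-one | COC1=C(C)C(=O)CC(C)=C1Cc1c(OCc2ccccc2)c(C)c(OCc2ccccc2)cc1OCc1ccccc1 | intermediate
22 | 3-methoxy-2,5-dimethyl-4-{[2,4,6-tris(benzyloxy)-3-methylphenyl]methyl}phenol | COc1c(C)c(O)cc(C)c1Cc1c(OCc2ccccc2)c(C)c(OCc2ccccc2)cc1OCc1ccccc1 | intermediate
23 | 2-[(4-hydroxy-2-methoxy-3,6-dimethylphenyl)methyl]-4-methylbenzene-1,3,5-triol | COc1c(C)c(O)cc(C)c1Cc1c(O)c(C)c(O)cc1O | intermediate
24 | butanoic acid | CCCC(=O)O | starting material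
25 | 1-{3-[(3-butanoyl-2,4,6-trihydroxy-5-methylphenyl)methyl]-6-hydroxy-4-methoxy-2,5-dimethylphenyl}butan-1-one | CCCC(=O)c1c(C)c(Cc2c(O)c(C)c(O)c(C(=O)CCC)c2O)c(OC)c(C)c1O | target

Total step count: 11. Longest linear sequence: 10 steps (steps 1 to 7 and 9 to 11); step 8 is a one-step branch.

Steps most likely to fail

Step 9. The vinylketene may be consumed by dimerisation, or by addition of the phenol as it forms, faster than it undergoes the bimolecular [2+2]; the regiochemical sense of that cycloaddition may also be incomplete. The fallback gives up the annulation of ring A and joins two preformed acylated rings through the methylene, using only Friedel–Crafts chemistry at positions that are each the sole free carbon of their ring. It sets out from 1 and 24 and comes back at target 25. Acylation of 1 with 24 in BF3·OEt2 would give 1-(2,4,6-trihydroxy-3-methylphenyl)butan-1-one F1. The same acylation of commercial 2,5-dimethylbenzene-1,3-diol, whose two free carbons are equivalent, would give 1-(2,4-dihydroxy-3,6-dimethylphenyl)butan-1-one F2. MeI and K2CO3 in acetone would methylate the hydroxyl that is not hydrogen-bonded to the ketone, giving 1-(2-hydroxy-4-methoxy-3,6-dimethylphenyl)butan-1-one F3. Blanc chloromethylation (paraformaldehyde, HCl, AcOH) at the one free carbon of F3 would give 1-[3-(chloromethyl)-6-hydroxy-4-methoxy-2,5-dimethylphenyl]butan-1-one F4. Friedel–Crafts benzylation of the one free carbon of F1 by F4 (ZnCl2, dioxane, 60 °C) would then give 25.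

Step 5. The benzylic bromide may ionise and attack the unsubstituted ring carbon C5′ of a second molecule (self-condensation) during its preparation, handling or reaction with the acetylide. The fallback blocks C5′ with a bromine that travels as a spectator and is removed in the hydrogenolysis. It sets out from 4 and comes back at 23.
- NBS in DMF at 0 °C would brominate the single free ring carbon of 4 to give 2,4,6-tris(benzyloxy)-3-bromo-5-methylbenzaldehyde F5.
- NaBH4 would give [2,4,6-tris(benzyloxy)-3-bromo-5-methylphenyl]methanol F6.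
- PBr3 would give 1,3,5-tris(benzyloxy)-2-bromo-4-(bromomethyl)-6-methylbenzene F7, which has no nucleophilic ring carbon left.
- Alkylation of 8 in THF/DMPU would give 1,3,5-tris(benzyloxy)-2-bromo-4-(3-ethoxyprop-2-yn-1-yl)-6-methylbenzene F8.
- Treatment with 10 and Et3N would give 3-ethoxy-2-{[2,4,6-tris(benzyloxy)-3-bromo-5-methylphenyl]methyl}cyclobut-2-en-1-one F9.
- MeLi at −78 °C (too slow in bromine–lithium exchange to touch the aryl bromide) and then aqueous HCl would give 3-methyl-2-{[2,4,6-tris(benzyloxy)-3-bromo-5-methylphenyl]methyl}cyclobut-2-en-1-one F10.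
- Heating with 17 would give 3-methoxy-2,5-dimethyl-4-{[2,4,6-tris(benzyloxy)-3-bromo-5-methylphenyl]methyl}phenol F11.
- Hydrogenation of F11 over Pd/C with NaOAc would cleave the benzyl ethers and the aryl bromide together and give 23.

Step 11. The Lewis acid may cleave or scramble the electron-rich methylene bridge (ipso-protonation, retro-Friedel–Crafts), or the acylation may stall at the ester stage at the hindered C1 of ring A. The fallback brings in both butanoyl groups by carbanion acylation before deprotection. It sets out from 22 and comes back at target 25.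
- BnBr and K2CO3 in DMF would give 1-(benzyloxy)-3-methoxy-2,5-dimethyl-4-{[2,4,6-tris(benzyloxy)-3-methylphenyl]methyl}benzene F12.
- NBS (2 equiv) in MeCN would brominate the only two ring C–H positions of the core, C1 and C5′, to give 1-(benzyloxy)-6-bromo-3-methoxy-2,5-dimethyl-4-{[2,4,6-tris(benzyloxy)-3-bromo-5-methylphenyl]methyl}benzene F13.
- Double bromine–lithium exchange with t-BuLi in THF at −78 °C and acylation with N-methoxy-N-methylbutanamide would give 1-{6-(benzyloxy)-3-{[2,4,6-tris(benzyloxy)-3-butanoyl-5-methylphenyl]methyl}-4-methoxy-2,5-dimethylphenyl}butan-1-one F14.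
- Hydrogenolysis (H2, Pd/C, EtOAc) would give 25.

Further compounds
F1 | step 9 | 1-(2,4,6-trihydroxy-3-methylphenyl)butan-1-one | CCCC(=O)c1c(O)cc(O)c(C)c1O
F2 | step 9 | 1-(2,4-dihydroxy-3,6-dimethylphenyl)butan-1-one | CCCC(=O)c1c(C)cc(O)c(C)c1O
F3 | step 9 | 1-(2-hydroxy-4-methoxy-3,6-dimethylphenyl)butan-1-one | CCCC(=O)c1c(C)cc(OC)c(C)c1O
F4 | step 9 | 1-[3-(chloromethyl)-6-hydroxy-4-methoxy-2,5-dimethylphenyl]butan-1-one | CCCC(=O)c1c(C)c(CCl)c(OC)c(C)c1O
F5 | step 5 | 2,4,6-tris(benzyloxy)-3-bromo-5-methylbenzaldehyde | O=Cc1c(OCc2ccccc2)c(C)c(OCc2ccccc2)c(Br)c1OCc1ccccc1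
F6 | step 5 | [2,4,6-tris(benzyloxy)-3-bromo-5-methylphenyl]methanol | OCc1c(OCc2ccccc2)c(C)c(OCc2ccccc2)c(Br)c1OCc1ccccc1
F7 | step 5 | 1,3,5-tris(benzyloxy)-2-bromo-4-(bromomethyl)-6-methylbenzene | BrCc1c(OCc2ccccc2)c(C)c(OCc2ccccc2)c(Br)c1OCc1ccccc1
F8 | step 5 | 1,3,5-tris(benzyloxy)-2-bromo-4-(3-ethoxyprop-2-yn-1-yl)-6-methylbenzene | CCOC#CCc1c(OCc2ccccc2)c(C)c(OCc2ccccc2)c(Br)c1OCc1ccccc1
F9 | step 5 | 3-ethoxy-2-{[2,4,6-tris(benzyloxy)-3-bromo-5-methylphenyl]methyl}cyclobut-2-en-1-one | CCOC1=C(Cc2c(OCc3ccccc3)c(C)c(OCc3ccccc3)c(Br)c2OCc2ccccc2)C(=O)C1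
F10 | step 5 | 3-methyl-2-{[2,4,6-tris(benzyloxy)-3-bromo-5-methylphenyl]methyl}cyclobut-2-en-1-one | CC1=C(Cc2c(OCc3ccccc3)c(C)c(OCc3ccccc3)c(Br)c2OCc2ccccc2)C(=O)C1
F11 | step 5 | 3-methoxy-2,5-dimethyl-4-{[2,4,6-tris(benzyloxy)-3-bromo-5-methylphenyl]methyl}phenol | COc1c(C)c(O)cc(C)c1Cc1c(OCc2ccccc2)c(C)c(OCc2ccccc2)c(Br)c1OCc1ccccc1
F12 | step 11 | 1-(benzyloxy)-3-methoxy-2,5-dimethyl-4-{[2,4,6-tris(benzyloxy)-3-methylphenyl]methyl}benzene | COc1c(C)c(OCc2ccccc2)cc(C)c1Cc1c(OCc2ccccc2)c(C)c(OCc2ccccc2)cc1OCc1ccccc1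
F13 | step 11 | 1-(benzyloxy)-6-bromo-3-methoxy-2,5-dimethyl-4-{[2,4,6-tris(benzyloxy)-3-bromo-5-methylphenyl]methyl}benzene | COc1c(C)c(OCc2ccccc2)c(Br)c(C)c1Cc1c(OCc2ccccc2)c(C)c(OCc2ccccc2)c(Br)c1OCc1ccccc1
F14 | step 11 | 1-{6-(benzyloxy)-3-{[2,4,6-tris(benzyloxy)-3-butanoyl-5-methylphenyl]methyl}-4-methoxy-2,5-dimethylphenyl}butan-1-one | CCCC(=O)c1c(C)c(Cc2c(OCc3ccccc3)c(C)c(OCc3ccccc3)c(C(=O)CCC)c2OCc2ccccc2)c(OC)c(C)c1OCc1ccccc1
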